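## Retrosynthetic overview

1. Ring numbering follows the name cyclohex-4-ene-1,3-diol (C-1 carries the side chain). The ring holds a (Z)-pent-2-ene-1,5-diol, O–C-3–C-4=C-5–C-6–C-1–O: the tertiary carbinol C-1 is homoallylic, and the secondary carbinol C-3 is allylic and 1,3 to C-1 across the C-2 methylene. This is the feature the key step uses.
2. Key disconnections: C-6–C-1 (allyl transfer to a C-1 ketone from boron held on O-3) and C-4=C-5 (ring-closing metathesis), both made in one flask from the acyclic β-hydroxy ketone 15. The cyclohexene is the only ring built and is closed in this step.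
3. The boron tether delivers the allyl group anti to the C-3 vinyl group, so the cascade gives the (1S,3R) trans diol. Mitsunobu inversion at C-3 then gives the cis (1S,3S) target.
4. Ketone 15 comes from 1,3-dithiane as a C-1 acyl-anion linchpin: alkylation with the side-chain bromide, then with (R)-epichlorohydrin (C-2 to C-4), sulfonium-ylide methylenation to the vinyl carbinol, and unmasking.
5. Side chain (sixteen carbons from C-1 to the phenyl ring): acetylide alkylation of 1,11-dibromoundecane with 5-phenylpent-1-yne, then Lindlar semihydrogenation to the Z-alkene.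

Key step: step 8

## Route

Step 1
Reactants: 1 5-phenylpent-1-yne; 2 1,11-dibromoundecane
Product: 4 (16-bromohexadec-4-yn-1-yl)benzene, via lithium acetylide 3 (not isolated)
Conditions: n-BuLi, THF, −78 °C; then 2 (3 equiv), DMPU, −78 °C → rt
Reagents that add atoms: none
Why: SN2 alkylation of a lithium acetylide by a primary bromide in a dipolar aprotic cosolvent, with the excess of dibromide limiting double alkylation.

Step 2
Reactants: 4 (16-bromohexadec-4-yn-1-yl)benzene
Product: 5 [(4Z)-16-bromohexadec-4-en-1-yl]benzene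
Conditions: H2 (1 atm), Lindlar catalyst (Pd/CaCO3, Pb(OAc)2-poisoned), quinoline, EtOAc, rt
Reagents that add atoms: none
Why: Lindlar semihydrogenation adds hydrogen syn on the poisoned palladium surface and should stop at the Z-alkene, leaving the primary bromide and the arene untouched.

Step 3
Reactants: 6 1,3-dithiane; 5 [(4Z)-16-bromohexadec-4-en-1-yl]benzene
Product: 8 2-[(12Z)-16-phenylhexadec-12-en-1-yl]-1,3-dithiane, via 2-lithio-1,3-dithiane 7 (not isolated)
Conditions: n-BuLi, THF, −30 °C; then 5, −78 °C → rt
Reagents that add atoms: none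
Why: Corey–Seebach alkylation, in which the sulfur-stabilised C-2 anion displaces the primary bromide (SN2) and installs the future ketone carbon C-1 as an acyl-anion equivalent.

Step 4
Reactants: 8 2-[(12Z)-16-phenylhexadec-12-en-1-yl]-1,3-dithiane; 9 (2R)-2-(chloromethyl)oxirane
Product: 12 2-{[(2R)-oxiran-2-yl]methyl}-2-[(12Z)-16-phenylhexadec-12-en-1-yl]-1,3-dithiane, via lithiated dithiane 10 (not isolated), via chlorohydrin alkoxide 11 (not isolated)
Conditions: t-BuLi, THF/HMPA (10:1), −78 °C; then 9, −78 → 0 °C
Reagents that add atoms: none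
Why: A second Corey–Seebach metalation and SN2 opening of the epoxide at its ring CH2, followed by closure of the chlorohydrin alkoxide onto the CH2Cl carbon, breaks no bond to the stereocentre, so its configuration is carried over from 9.

Step 5
Reactants: 12 2-{[(2R)-oxiran-2-yl]methyl}-2-[(12Z)-16-phenylhexadec-12-en-1-yl]-1,3-dithiane
Product: 14 (2R)-1-{2-[(12Z)-16-phenylhexadec-12-en-1-yl]-1,3-dithian-2-yl}but-3-en-2-ol, via sulfonium betaine 13 (not isolated)
Conditions: Me3S+ I−, n-BuLi, THF, −10 °C → rt
Reagents that add atoms: trimethylsulfonium iodide, C[S+](C)C.[I-]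
Why: Dimethylsulfonium methylide opens the terminal epoxide at CH2 and the betaine loses dimethyl sulfide by β-elimination, a one-carbon epoxide-to-allylic-alcohol homologation that leaves the carbinol stereocentre untouched.

Step 6
Reactants: 14 (2R)-1-{2-[(12Z)-16-phenylhexadec-12-en-1-yl]-1,3-dithian-2-yl}but-3-en-2-ol
Product: 15 (3R,17Z)-3-hydroxy-21-phenylhenicosa-1,17-dien-5-one
Conditions: MeI, CaCO3, MeCN/H2O (9:1), 45 °C
Reagents that add atoms: water, O
Why: Alkylative hydrolysis of the dithioketal (S-methylation, then attack of water) under carbonate buffering should unmask the ketone without acid that could dehydrate the β-hydroxy ketone or touch the alkenes.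

Step 7
Reactants: 16 allylmagnesium bromide; 17 triisopropyl borate
Product: 19 diisopropyl allylboronate, via borate ate complex 18 (not isolated)
Conditions: Et2O, −78 °C → rt; then HCl in Et2O (1 equiv), 0 °C; distillation
Reagents that add atoms: none
Why: Transmetalation from magnesium to boron through the ate complex, then protonolysis of one isopropoxide, is the standard preparation of allylboronic esters.

Step 8
Reactants: 15 (3R,17Z)-3-hydroxy-21-phenylhenicosa-1,17-dien-5-one; 19 diisopropyl allylboronate
Product: 23 (1S,3R)-1-[(12Z)-16-phenylhexadec-12-en-1-yl]cyclohex-4-ene-1,3-diol, via mixed allylboronate 20 (not isolated), via cyclic borate 21 (not isolated), via diene diol 22 (not isolated)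
Conditions: 19, CH2Cl2, 0 °C → rt; then pinacol, rt; then RuCl2(=CHPh)(PCy3)2 (first-generation Grubbs catalyst, 5 mol%), 1,4-benzoquinone (10 mol%), CH2Cl2 (5 mM), 40 °C
Reagents that add atoms: none
Why: The hydroxyl of 15 exchanges an isopropoxy group of 19, the ketone oxygen binds the same boron, and the allyl group passes from boron to the carbonyl carbon (ring C-1) through a chair–chair bicyclic transition state (six-membered O–B–O chelate fused to the six-membered allylboration array) to give borate 21; pinacol then frees diol 22 and the ruthenium alkylidene joins its two monosubstituted alkenes with loss of ethene. The closest known reaction types are the hydroxyl-directed allylboration of α- and β-hydroxy ketones with B-allyldialkoxyboranes and the ring-closing metathesis of 1,7-dienes carrying free allylic and homoallylic hydroxyls. The cyclohexene, the only ring formed, is closed by ring-closing olefin metathesis between the vinyl group on C-3 and the allyl group on C-1 (new C-4=C-5 bond, cis by ring constraint) after the allyl transfer has made the C-6–C-1 bond. The new stereocentre C-1 is controlled by the C-3 carbinol: the vinyl group sits equatorial on the chelate, away from the allyl bridge, and the allyl group enters axially, anti to it, which should give 1S and, after ring closure, the trans 1,3-diol that step 9 corrects at C-3. The step needs facial selectivity at the ketone, secured by the boron tether on the free C-3 hydroxyl, and chemoselectivity for the two terminal alkenes over the remote Z-alkene, secured by the less active first-generation catalyst, the favoured six-membered ring and high dilution; benzoquinone is there to suppress ruthenium-hydride isomerisation of the allylic alcohol.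

Step 9
Reactants: 23 (1S,3R)-1-[(12Z)-16-phenylhexadec-12-en-1-yl]cyclohex-4-ene-1,3-diol
Product: 24 (1S,5S)-5-hydroxy-5-[(12Z)-16-phenylhexadec-12-en-1-yl]cyclohex-2-en-1-yl 4-nitrobenzoate
Conditions: 4-nitrobenzoic acid, PPh3, DIAD, THF, 0 °C → rt
Reagents that add atoms: 4-nitrobenzoic acid, O=C(O)c1ccc(cc1)[N+](=O)[O-]
Why: Mitsunobu esterification, in which the C-3 oxyphosphonium ion is displaced by 4-nitrobenzoate with SN2 inversion (3R to 3S, now cis to the tertiary hydroxyl, which is too hindered to react).

Step 10
Reactants: 24 (1S,5S)-5-hydroxy-5-[(12Z)-16-phenylhexadec-12-en-1-yl]cyclohex-2-en-1-yl 4-nitrobenzoate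
Product: 25 (1S,3S)-1-[(12Z)-16-phenylhexadec-12-en-1-yl]cyclohex-4-ene-1,3-diol
Conditions: K2CO3 (cat.), MeOH, rt
Reagents that add atoms: none
Why: Base-catalysed transesterification cleaves the activated ester at the acyl carbon, so the C-3 configuration is retained and the tertiary alcohol and both alkenes stay untouched.

## Compound list

1 | 5-phenylpent-1-yne | C#CCCCc1ccccc1 | starting material
2 | 1,11-dibromoundecane | BrCCCCCCCCCCCBr | starting material
3 | lithium 5-phenylpent-1-yn-1-ide | [Li]C#CCCCc1ccccc1 | intermediate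
4 | (16-bromohexadec-4-yn-1-yl)benzene | BrCCCCCCCCCCCC#CCCCc1ccccc1 | intermediate
5 | [(4Z)-16-bromohexadec-4-en-1-yl]benzene | BrCCCCCCCCCCC/C=C\CCCc1ccccc1 | intermediate
6 | 1,3-dithiane | C1CSCSC1 | starting material
7 | 2-lithio-1,3-dithiane | [Li]C1SCCCS1 | intermediate
8 | 2-[(12Z)-16-phenylhexadec-12-en-1-yl]-1,3-dithiane | C1CSC(SC1)CCCCCCCCCCC/C=C\CCCc2ccccc2 | intermediate
9 | (2R)-2-(chloromethyl)oxirane, (R)-epichlorohydrin | ClC[C@H]1CO1 | starting material
10 | 2-lithio-2-[(12Z)-16-phenylhexadec-12-en-1-yl]-1,3-dithiane | [Li]C1(SCCCS1)CCCCCCCCCCC/C=C\CCCc2ccccc2 | intermediate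
11 | lithium (2R)-1-chloro-3-{2-[(12Z)-16-phenylhexadec-12-en-1-yl]-1,3-dithian-2-yl}propan-2-olate | ClC[C@H](O[Li])CC1(SCCCS1)CCCCCCCCCCC/C=C\CCCc2ccccc2 | intermediate
12 | 2-{[(2R)-oxiran-2-yl]methyl}-2-[(12Z)-16-phenylhexadec-12-en-1-yl]-1,3-dithiane | C1CSC(SC1)(CCCCCCCCCCC/C=C\CCCc2ccccc2)C[C@@H]3CO3 | intermediate
13 | dimethyl[(3S)-3-oxido-4-{2-[(12Z)-16-phenylhexadec-12-en-1-yl]-1,3-dithian-2-yl}butyl]sulfonium (inner salt) | C[S+](C)CC[C@H]([O-])CC1(SCCCS1)CCCCCCCCCCC/C=C\CCCc2ccccc2 | intermediate
14 | (2R)-1-{2-[(12Z)-16-phenylhexadec-12-en-1-yl]-1,3-dithian-2-yl}but-3-en-2-ol | C1CSC(SC1)(CCCCCCCCCCC/C=C\CCCc2ccccc2)C[C@@H](O)C=C | intermediate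
15 | (3R,17Z)-3-hydroxy-21-phenylhenicosa-1,17-dien-5-one | C=C[C@H](O)CC(=O)CCCCCCCCCCC/C=C\CCCc1ccccc1 | intermediate
16 | allylmagnesium bromide | C=CC[Mg]Br | starting material
17 | triisopropyl borate | CC(C)OB(OC(C)C)OC(C)C | starting material
18 | bromomagnesium allyltriisopropoxyborate | C=CC[B-](OC(C)C)(OC(C)C)OC(C)C.[Mg+]Br | intermediate
19 | diisopropyl allylboronate (dipropan-2-yl prop-2-en-1-ylboronate) | C=CCB(OC(C)C)OC(C)C | intermediate
20 | propan-2-yl (3R,17Z)-5-oxo-21-phenylhenicosa-1,17-dien-3-yl prop-2-en-1-ylboronate | C=C[C@H](OB(CC=C)OC(C)C)CC(=O)CCCCCCCCCCC/C=C\CCCc1ccccc1 | intermediate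
21 | (4S,6R)-6-ethenyl-4-[(12Z)-16-phenylhexadec-12-en-1-yl]-2-(propan-2-yloxy)-4-(prop-2-en-1-yl)-1,3,2-dioxaborinane | CC(C)OB1O[C@@H](C=C)C[C@@](CC=C)(CCCCCCCCCCC/C=C\CCCc2ccccc2)O1 | intermediate
22 | (3R,5S,17Z)-21-phenyl-5-(prop-2-en-1-yl)henicosa-1,17-diene-3,5-diol | C=C[C@H](O)C[C@@](O)(CC=C)CCCCCCCCCCC/C=C\CCCc1ccccc1 | intermediate
23 | (1S,3R)-1-[(12Z)-16-phenylhexadec-12-en-1-yl]cyclohex-4-ene-1,3-diol | O[C@H]1C=CC[C@@](O)(CCCCCCCCCCC/C=C\CCCc2ccccc2)C1 | intermediate
24 | (1S,5S)-5-hydroxy-5-[(12Z)-16-phenylhexadec-12-en-1-yl]cyclohex-2-en-1-yl 4-nitrobenzoate | O=C(O[C@@H]1C=CC[C@@](O)(CCCCCCCCCCC/C=C\CCCc2ccccc2)C1)c3ccc(cc3)[N+](=O)[O-] | intermediate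
25 | (1S,3S)-1-[(12Z)-16-phenylhexadec-12-en-1-yl]cyclohex-4-ene-1,3-diol | O[C@@H]1C=CC[C@@](O)(CCCCCCCCCCC/C=C\CCCc2ccccc2)C1 | target

## Step count and risks

Total step count: 10.
Longest linear sequence: 9 steps (steps 1–6 and 8–10, from 1 to 25); step 7 is a one-step branch that makes the allyl reagent.

Steps most likely to fail:

**Step 8.** The allyl transfer may partly escape the boron chelate, which would weaken the 1,3-induction. During ring closure, ruthenium hydrides may isomerise the allylic alcohol, or the catalyst may attack the remote Z-alkene. The fallback sets out from 15 and comes back to the route at 23, with the two events separated and the carbinol masked. Ketone 15 is treated with 4-methoxybenzyl 2,2,2-trichloroacetimidate and catalytic camphorsulfonic acid in CH2Cl2 to give the ether (3R,17Z)-3-[(4-methoxyphenyl)methoxy]-21-phenylhenicosa-1,17-dien-5-one F1. Hosomi–Sakurai allylation on the six-membered titanium chelate (TiCl4, allyltrimethylsilane, CH2Cl2, −78 °C), where the silane attacks from outside with the same anti sense, should give (3R,5S,17Z)-3-[(4-methoxyphenyl)methoxy]-21-phenyl-5-(prop-2-en-1-yl)henicosa-1,17-dien-5-ol F2. Ring-closing metathesis of this ether with RuCl2(=CHPh)(PCy3)2 in dilute CH2Cl2 should give (1S,3R)-3-[(4-methoxyphenyl)methoxy]-1-[(12Z)-16-phenylhexadec-12-en-1-yl]cyclohex-4-en-1-ol F3. DDQ in wet CH2Cl2 then removes the ether and returns 23.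

**Step 9.** The oxyphosphonium ion may ionise or be attacked with allylic transposition (SN2′ at C-5). Because the allyl unit C-3–C-4–C-5 is flanked by two methylenes, this would erode stereochemical purity; elimination to a diene is also possible. The fallback sets out from 23 and comes back to the route at 25, and it avoids any allylic substitution. MnO2 in CH2Cl2 should oxidise only the allylic alcohol, giving (5S)-5-hydroxy-5-[(12Z)-16-phenylhexadec-12-en-1-yl]cyclohex-2-en-1-one F4. Corey–Bakshi–Shibata reduction of this enone with the (R)-2-methyl oxazaborolidine and catecholborane (toluene, −78 °C), with the alkenyl side acting as the large group, should give the 3S (cis) carbinol 25 directly. Any wrong-face reduction would appear as the separable trans diol 23.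

**Step 5.** With the excess of ylide, a second methylene transfer (oxetane formation) or base-induced decomposition of the hindered epoxide may compete with the wanted β-elimination. The fallback sets out from 8 and comes back to the route at 14, replacing steps 4 and 5. Lithiated dithiane 10 (from 8, t-BuLi, THF/HMPA, −78 °C) is added to (2S)-2-ethenyloxirane; SN2 attack at the ring CH2 should give 14 in one operation after aqueous work-up.

Further compounds
F1 | step 8 | (3R,17Z)-3-[(4-methoxyphenyl)methoxy]-21-phenylhenicosa-1,17-dien-5-one | C=C[C@H](OCc1ccc(OC)cc1)CC(=O)CCCCCCCCCCC/C=C\CCCc2ccccc2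
F2 | step 8 | (3R,5S,17Z)-3-[(4-methoxyphenyl)methoxy]-21-phenyl-5-(prop-2-en-1-yl)henicosa-1,17-dien-5-ol | C=C[C@H](OCc1ccc(OC)cc1)C[C@@](O)(CC=C)CCCCCCCCCCC/C=C\CCCc2ccccc2
F3 | step 8 | (1S,3R)-3-[(4-methoxyphenyl)methoxy]-1-[(12Z)-16-phenylhexadec-12-en-1-yl]cyclohex-4-en-1-ol | COc1ccc(CO[C@H]2C=CC[C@@](O)(CCCCCCCCCCC/C=C\CCCc3ccccc3)C2)cc1
F4 | step 9 | (5S)-5-hydroxy-5-[(12Z)-16-phenylhexadec-12-en-1-yl]cyclohex-2-en-1-one | O=C1C=CC[C@@](O)(CCCCCCCCCCC/C=C\CCCc2ccccc2)C1
F0 | step 5 | none | none
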